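- I decide to follow one number through gamma, the flask charged at once at 5 °C: the split φ, the share of first product that takes a second partner to bis adduct and does not fall to side product.

| setting | gamma | zeta | beta | delta | epsilon |
|---|---|---|---|---|---|
| substrate | 0.16 M | 0.16 M | 0.16 M | 0.16 M (fed, over 2.5 h) | 0.16 M (fed, over 2.5 h) |
| partner | 3.00 equiv | 3.00 equiv (fed, over 2.5 h) | 3.00 equiv | 3.00 equiv | 3.00 equiv |
| temperature | 5 °C | 5 °C |  | 5 °C |  |
| time | 4.0 h | 4.0 h | 4.0 h | 4.0 h | 4.0 h |
| remark | everything together at the start | all else is in the flask from the start; the feed brings no volume worth counting | everything together at the start at −25 °C, warmed to 5 °C at 2.5 h | all else is in the flask from the start; the feed brings no volume worth counting | the addition at −25 °C, then warmed to 5 °C; the feed brings no volume worth counting |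

    substrate + partner → first product (k1 = 0.010 M⁻¹ min⁻¹, Ea1 = 56.0 kJ mol⁻¹)
    partner + tris adduct → tetra adduct (k2 = 0.0061 M⁻¹ min⁻¹, Ea2 = 51.0 kJ mol⁻¹)
    partner + bis adduct → tris adduct (k3 = 0.0096 M⁻¹ min⁻¹, Ea3 = 74.0 kJ mol⁻¹)
    first product → side product (k4 = 0.030 min⁻¹, Ea4 = 87.0 kJ mol⁻¹)
    crystals ⇌ bis adduct, rate k5*(cs5 - [bis adduct]) while solid is left; crystals form when [bis adduct] > cs5 (cs5 = 3.7 mM, k5 = 0.69 min⁻¹)
    partner + first product → bis adduct (k6 = 0.063 M⁻¹ min⁻¹, Ea6 = 66.0 kJ mol⁻¹)
    (constants at 5 °C)

- for bis adduct the crystals are counted in
- as a solid, counted per litre of solution: crystals
- at 5 °C the constants are as listed, elsewhere as the activation energies make them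

1. the best flask by amount of bis adduct, in percent of the substrate charged; "all alike" if 1.5 percentage points covers them all (gamma / zeta / beta / delta / epsilon / all alike)
2. amount of bis adduct at the end, in percent of the substrate charged, gamma
3. amount of bis adduct at the end, in percent of the substrate charged, zeta
4. amount of bis adduct at the end, in percent of the substrate charged, beta
5. amount of bis adduct at the end, in percent of the substrate charged, delta
6. amount of bis adduct at the end, in percent of the substrate charged, epsilon

- In the first instants of gamma, partner stands at 0.480 M, so φ, the bis rate constant times [partner] divided by that same product plus the side-product rate constant, is 50.2%, about half.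
- At that partner, substrate in gamma has a pseudo-first-order half-life near 2.41 h, while first product, with the same partner, has half-lives of 0.38 h towards bis adduct and 0.39 h towards side product. These are both shorter, so I treat first product as a small resting state and let φ split the substrate lost.
- In the middle of gamma, partner sinks. If it held still, conversion would reach 68.4%; each substrate converted takes one partner, plus φ of another, which leaves 0.316 M and a mean of 0.398 M.
- I go round again with that mean for gamma: conversion falls to 61.5% and φ to 45.5%.
- Their product, my estimate for the end of gamma, is 28.0%, which counts bis adduct, tris adduct and tetra adduct together, along with φ's share of any first product still unsplit.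
- Bis adduct above 3.7 mM crystallises in gamma, so I hold the dissolved part near that level, and the step to tris adduct from there, reckoned at my mean partner over the whole 4.0 h, costs about 2.12%, less than the total. I commit to a little under 25.9% for gamma.
- Zeta and delta are fed over their first 2.5 h, beta stands cold for that span and epsilon is both fed and cold, and that span is about as long as the substrate half-life in gamma, so I pick gamma as best.
- The forecast also names gamma, with 25.7% for gamma, 17.3% for zeta, 14.2% for beta, 20.5% for delta and 13.6% for epsilon, on the ground that “the first product splits roughly evenly between bis adduct and side product”.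
- The simulation gives gamma as best, with 24.6% for gamma, 17.5% for zeta, 13.4% for beta, 19.1% for delta and 12.9% for epsilon.
- My φ for gamma was 50.2% at the charge and 45.5% at my mean, and the end state of gamma reads 45.7% as bis, tris and tetra adducts over those plus side product. For delta, the mean partner of 0.458 M over the first 2.5 h gives φ of 49.0% for that span, and the end state of delta, which also holds the later hours, reads 46.7%. Gamma has not come to rest at 4.00 h, with substrate at 38.8%. By 40.0 h its substrate is down to 0.197%, side product stands at 57.6%, tetra adduct at 10.3%, and bis adduct at 28.3%.

The constants are those of an exercise; the rest is arithmetic.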